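**Assumptions**
- The target SMILES has no stereocentre and no stereogenic double bond, so the molecule is achiral and no stereocontrol is needed at any step.
- tert-Butyl 2-methylbut-3-en-2-yl carbonate (6) is treated as a purchasable reagent; if not, it is one step from 2-methylbut-3-en-2-ol and Boc2O.

**Retrosynthetic overview**
1. Last step: aromatic Claisen rearrangement of a 6-O-prenyl benzofuran puts the 1,1-dimethylallyl group on C7 and frees the 6-OH, so no protecting groups are used.
2. The furan ring (formed last) comes from a Sonogashira coupling/5-endo-dig annulation of a symmetric 2-iodo-5-(prenyloxy)resorcinol with a hindered aryl alkyne.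
3. The aryl alkyne comes from 3,5-dihydroxybenzaldehyde: O-tert-prenylation, double Claisen to the 2,6-diprenyl aldehyde, aldehyde-to-alkyne homologation, then acid closure of one prenyl/OH pair to the chroman (pyran ring formed first).
4. The iodide comes from phloroglucinol: mono-O-prenylation, then iodination between the two free hydroxyls.

**Route**

Step 1
Reactants: 1 phloroglucinol (benzene-1,3,5-triol, 3 equiv); 2 prenol (3-methylbut-2-en-1-ol)
Product: 3, 5-[(3-methylbut-2-en-1-yl)oxy]benzene-1,3-diol
Conditions: PPh3, DIAD, THF, 0 °C → rt
Reagents that add atoms: prenol (compound 2), CC(C)=CCO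
Why: Mitsunobu etherification is O-selective (no C-prenylation of the ambident phloroglucinol anion), and the threefold excess of cheap, water-extractable 1 holds the reaction at the mono-ether.

Step 2
Reactants: 3
Product: 4, 2-iodo-5-[(3-methylbut-2-en-1-yl)oxy]benzene-1,3-diol
Conditions: I2 (1.0 equiv), NaHCO3, THF/H2O, 0 °C
Reagents that add atoms: iodine, II
Why: Electrophilic aromatic iodination under I2/NaHCO3 goes kinetically to the carbon between the two hydroxyls (as it does for resorcinol itself), which is also para to the ether oxygen, and the phenoxide outcompetes the ether alkene for the single equivalent of iodine.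

Step 3
Reactants: 5, 3,5-dihydroxybenzaldehyde; 6, tert-butyl 2-methylbut-3-en-2-yl carbonate (2.5 equiv)
Product: 7, 3,5-bis[(2-methylbut-3-en-2-yl)oxy]benzaldehyde
Conditions: Pd(PPh3)4 (2 mol%), 4 Å MS, THF, 0 °C
Reagents that add atoms: tert-butyl 2-methylbut-3-en-2-yl carbonate (compound 6), C=CC(C)(C)OC(=O)OC(C)(C)C
Why: Tsuji–Trost O-allylation: Pd(0) ionises the carbonate (releasing CO2 and t-BuO⁻ as the base) and the phenoxide attacks the more substituted terminus of the 1,1-dimethylallyl–Pd cation, giving the kinetic tertiary ether at low temperature.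

Step 4
Reactants: 7
Product: 8, 3,5-dihydroxy-2,6-bis(3-methylbut-2-en-1-yl)benzaldehyde
Conditions: o-xylene, 130 °C, Ar (acid-free glassware)
Reagents that add atoms: none
Why: Two aromatic Claisen [3,3] rearrangements transfer each allyl unit with inversion (tertiary ether becomes linear C-prenyl); each goes to the ortho carbon next to the meta electron-withdrawing CHO and para to the other oxygen, the two known directing effects that both favour C2/C6 over C4, and the dienone then tautomerises to the phenol.

Step 5
Reactants: 8; 9, dimethyl (1-diazo-2-oxopropyl)phosphonate (Ohira–Bestmann reagent)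
Product: 10, 5-ethynyl-4,6-bis(3-methylbut-2-en-1-yl)benzene-1,3-diol
Conditions: K2CO3 (4 equiv), MeOH, 0 °C → rt
Reagents that add atoms: Ohira–Bestmann reagent (compound 9), COP(=O)(OC)C(=[N+]=[N-])C(C)=O (supplies the terminal alkyne carbon)
Why: Seyferth–Gilbert homologation (Ohira–Bestmann variant: olefination, N2 loss, 1,2-H shift) tolerates free phenols and isolated alkenes, and the phenols are meta to the aldehyde so their phenoxides do not deactivate it.

Step 6
Reactants: 10
Product: 11, 5-ethynyl-2,2-dimethyl-6-(3-methylbut-2-en-1-yl)-3,4-dihydro-2H-chromen-7-ol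
Conditions: Amberlyst-15 (cat.), CH2Cl2, rt, stopped at about 50–60% conversion; 10 recovered and recycled
Reagents that add atoms: none
Why: Acid-catalysed intramolecular hydroalkoxylation (Markovnikov protonation of a prenyl alkene, capture of the tertiary cation by the adjacent phenol) closes one 2,2-dimethylchroman; the two prenyl/OH pairs are equivalent, so the yield is statistically capped near 50% per pass and the bis-chroman is separated as a non-phenolic by-product.

Step 7
Reactants: 4; 11
Product: 12, 2-[7-hydroxy-2,2-dimethyl-6-(3-methylbut-2-en-1-yl)-3,4-dihydro-2H-chromen-5-yl]-6-[(3-methylbut-2-en-1-yl)oxy]-1-benzofuran-4-ol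
Conditions: PdCl2(PPh3)2 (5 mol%), CuI (10 mol%), Et3N, DMF, degassed, 60 → 80 °C
Reagents that add atoms: none
Why: Sonogashira coupling followed in the same pot by Cu/Pd-promoted 5-endo-dig attack of an ortho phenol on the alkyne (Castro/Larock-type benzofuran annulation); the two ortho hydroxyls of 4 are equivalent so only one benzofuran can form, and a linear alkyne tolerates the di-ortho-substituted aryl group.

Step 8
Reactants: 12
Product: 13, Artopetelin C, 2-[7-hydroxy-2,2-dimethyl-6-(3-methylbut-2-en-1-yl)-3,4-dihydro-2H-chromen-5-yl]-7-(2-methylbut-3-en-2-yl)-1-benzofuran-4,6-diol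
Conditions: PhNEt2, 180–190 °C, Ar, 1–2 h
Reagents that add atoms: none
Why: Aromatic Claisen [3,3] rearrangement of the aryl prenyl ether with allyl inversion gives the 1,1-dimethylallyl group and frees the 6-OH; migration should favour C7 over C5 because the benzofuran C6–C7 bond has the higher π-bond order (as 2-naphthyl and 7-coumarinyl allyl ethers migrate to the angular carbon) and C7 is para to the 4-OH donor, while the para position (C3a) is a ring fusion so no Claisen–Cope path exists.

**Compound list**

1 | phloroglucinol | Oc1cc(O)cc(O)c1 | starting material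
2 | prenol (3-methylbut-2-en-1-ol) | CC(C)=CCO | starting material
3 | 5-[(3-methylbut-2-en-1-yl)oxy]benzene-1,3-diol | CC(C)=CCOc1cc(O)cc(O)c1 | intermediate
4 | 2-iodo-5-[(3-methylbut-2-en-1-yl)oxy]benzene-1,3-diol | CC(C)=CCOc1cc(O)c(I)c(O)c1 | intermediate
5 | 3,5-dihydroxybenzaldehyde | O=Cc1cc(O)cc(O)c1 | starting material
6 | tert-butyl 2-methylbut-3-en-2-yl carbonate | C=CC(C)(C)OC(=O)OC(C)(C)C | starting material
7 | 3,5-bis[(2-methylbut-3-en-2-yl)oxy]benzaldehyde | C=CC(C)(C)Oc1cc(C=O)cc(OC(C)(C)C=C)c1 | intermediate
8 | 3,5-dihydroxy-2,6-bis(3-methylbut-2-en-1-yl)benzaldehyde | CC(C)=CCc1c(O)cc(O)c(CC=C(C)C)c1C=O | intermediate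
9 | dimethyl (1-diazo-2-oxopropyl)phosphonate | COP(=O)(OC)C(=[N+]=[N-])C(C)=O | starting material
10 | 5-ethynyl-4,6-bis(3-methylbut-2-en-1-yl)benzene-1,3-diol | C#Cc1c(CC=C(C)C)c(O)cc(O)c1CC=C(C)C | intermediate
11 | 5-ethynyl-2,2-dimethyl-6-(3-methylbut-2-en-1-yl)-3,4-dihydro-2H-chromen-7-ol | C#Cc1c(CC=C(C)C)c(O)cc2OC(C)(C)CCc12 | intermediate
12 | 2-[7-hydroxy-2,2-dimethyl-6-(3-methylbut-2-en-1-yl)chroman-5-yl]-6-[(3-methylbut-2-en-1-yl)oxy]-1-benzofuran-4-ol | CC(C)=CCOc1cc(O)c2cc(-c3c(CC=C(C)C)c(O)cc4OC(C)(C)CCc34)oc2c1 | intermediate
13 | Artopetelin C | C=CC(C)(C)c1c(O)cc(O)c2cc(-c3c(CC=C(C)C)c(O)cc4c3CCC(C)(C)O4)oc12 | target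

**Totals**
- Total steps: 8.
- Longest linear sequence: 6 (steps 3 → 4 → 5 → 6 → 7 → 8, from 3,5-dihydroxybenzaldehyde).

**Three steps most likely to fail, with fallbacks**

1. Step 8 (final Claisen). The risks are C5 versus C7 migration and thermal cyclisation or abnormal Claisen of the new ortho-(1,1-dimethylallyl)phenol. Fallback: install the reverse-prenyl group before the furan ring by a blocked Claisen. That is, take 3,5-bis(TBSO)phenol through ortho-iodination, O-prenylation and Claisen into the only free ortho carbon, then Sonogashira/annulation with 11 and TBAF removal of the silyl groups.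

2. Step 4 (double Claisen). Some migration to C4, between the two oxygens, would give 2,4-diprenyl isomers. Fallback: block C4 with bromine, starting from commercial 4-bromo-3,5-dihydroxybenzoic acid reduced to the aldehyde. Only C2 and C6 are then open, and the bromine is removed afterwards by Pd/formate hydrodehalogenation.

3. Step 7 (Sonogashira/annulation). The unprotected, very electron-rich iodoresorcinol 4 may deiodinate or couple sluggishly with the hindered alkyne. Fallback: make the C2–aryl bond by Suzuki–Miyaura coupling instead. Annulate 4 with TMS-acetylene to the 2-unsubstituted benzofuran, silylate the 4-OH, lithiate and borylate C2, and couple (SPhos-Pd) with the aryl bromide analogue of 11 made from 5-bromoresorcinol by the same O-tert-prenylation/Claisen/cyclisation sequence.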